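## Retrosynthetic overview

1. Target 11 ⇐ desilylation of 10; the only ring (the oxane, O bridging C7 and C11) is closed second to last by bromoetherification of bromohydrin 9, which makes the C7–O and C6–Br bonds.
2. 9 ⇐ terminal bromohydration of 8, the silyl ether of (3S,6E)-nerolidol.
3. 8 ⇐ isopropylidene Wittig on aldehyde 7 ⇐ ester 6, whose C8–C9 bond and (6E)-alkene come from a Johnson–Claisen [3,3]-sigmatropic rearrangement of carbinol 4 (key step).
4. 4 ⇐ isopropenyl Grignard addition to aldehyde 3 ⇐ selective ozonolysis of silylated (S)-linalool 1, which supplies C3.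

Assumption: (S)-(+)-linalool (coriandrol) of high enantiomeric purity is taken as purchasable.

Atom labels C1–C11 follow the nerolidol chain: C3 = carbinol carbon, C6 = acyclic CHBr, C7 = ring carbon bearing methyl, C10 = ring CHBr, C11 = CMe2.

Stereochemical outcome, stated plainly: C3 is bought. C6 and C7 are set from C10 in the ring closure. C10 itself is formed without control in step 7, so step 8 gives the target series and its 6S,7R,10S diastereomer in about equal amounts and they are separated there.

## Route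

Step 1
Reactants: 1 (S)-(+)-linalool, (3S)-3,7-dimethylocta-1,6-dien-3-ol
Product: 2 triethyl{[(3S)-3,7-dimethylocta-1,6-dien-3-yl]oxy}silane
Conditions: TESOTf, 2,6-lutidine, CH2Cl2, −78 → 0 °C
Reagents that add atoms: triethylsilyl trifluoromethanesulfonate, CC[Si](CC)(CC)OS(=O)(=O)C(F)(F)F
Why: Silyl ether formation with a silyl triflate masks the hindered tertiary C3 oxygen, so that it can neither enter the Claisen step nor attack the bromonium ion later, and leaves the bought C3 centre untouched.

Step 2
Reactants: 2 triethyl{[(3S)-3,7-dimethylocta-1,6-dien-3-yl]oxy}silane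
Product: 3 (4S)-4-methyl-4-[(triethylsilyl)oxy]hex-5-enal
Conditions: O3, CH2Cl2/MeOH, −78 °C, Sudan Red 7B end point; then Me2S, −78 °C → rt
Reagents that add atoms: ozone, [O-][O+]=O
Why: Ozonolysis with reductive work-up cleaves the electron-rich trisubstituted alkene much faster than the hindered vinyl group and gives the aldehyde that carries C1–C6.

Step 3
Reactants: 3 (4S)-4-methyl-4-[(triethylsilyl)oxy]hex-5-enal
Product: 4 (3RS,6S)-2,6-dimethyl-6-[(triethylsilyl)oxy]octa-1,7-dien-3-ol
Conditions: isopropenylmagnesium bromide, THF, −78 → 0 °C; aq. NH4Cl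
Reagents that add atoms: isopropenylmagnesium bromide, CC(=C)[Mg]Br
Why: Grignard 1,2-addition gives the 2-methylallylic alcohol needed for the Claisen step, and the new carbinol centre may be a mixture because it becomes sp2 in step 4.

Step 4
Reactants: 4 (3RS,6S)-2,6-dimethyl-6-[(triethylsilyl)oxy]octa-1,7-dien-3-ol
Product: 6 ethyl (4E,8S)-4,8-dimethyl-8-[(triethylsilyl)oxy]deca-4,9-dienoate, via mixed ketene acetal 5 (not isolated)
Conditions: MeC(OEt)3, EtCO2H (cat.), 140 °C, EtOH distilled off
Reagents that add atoms: triethyl orthoacetate, CC(OCC)(OCC)OCC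
Why: Johnson–Claisen [3,3]-sigmatropic rearrangement of the ketene acetal through a chair with the carbinol substituent equatorial forms the C8–C9 bond and the (6E)-trisubstituted alkene with high selectivity from either carbinol epimer, and this geometry later fixes the C6/C7 relationship.

Step 5
Reactants: 6 ethyl (4E,8S)-4,8-dimethyl-8-[(triethylsilyl)oxy]deca-4,9-dienoate
Product: 7 (4E,8S)-4,8-dimethyl-8-[(triethylsilyl)oxy]deca-4,9-dienal
Conditions: i-Bu2AlH, CH2Cl2, −78 °C; aq. potassium sodium tartrate
Reagents that add atoms: none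
Why: Partial hydride reduction of the ester at low temperature stops at the aluminium hemiacetal, which releases the aldehyde on work-up.

Step 6
Reactants: 7 (4E,8S)-4,8-dimethyl-8-[(triethylsilyl)oxy]deca-4,9-dienal
Product: 8 triethyl{[(3S,6E)-3,7,11-trimethyldodeca-1,6,10-trien-3-yl]oxy}silane
Conditions: i-PrPPh3I, n-BuLi, THF, 0 °C; then 7, −78 °C → rt
Reagents that add atoms: isopropyltriphenylphosphonium iodide, CC(C)[P+](c1ccccc1)(c1ccccc1)c1ccccc1.[I-]
Why: Wittig olefination with the unstabilised isopropylidene ylide turns the aldehyde into the terminal trisubstituted alkene, which has no geometry to control, and completes the farnesane skeleton.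

Step 7
Reactants: 8 triethyl{[(3S,6E)-3,7,11-trimethyldodeca-1,6,10-trien-3-yl]oxy}silane
Product: 9 (6E,10S)-3-bromo-2,6,10-trimethyl-10-[(triethylsilyl)oxy]dodeca-6,11-dien-2-ol, both C3 epimers (C10 of the chain), about 1:1
Conditions: NBS (1.05 equiv), THF/H2O 3:1, 0 °C
Reagents that add atoms: N-bromosuccinimide, O=C1CCC(=O)N1Br; water, O
Why: Bromohydration of the terminal, most exposed trisubstituted alkene, with water opening the bromonium ion at the tertiary carbon, gives the C10–Br/C11–OH pattern, but C3 is too remote to bias the alkene face, so the 10R and 10S epimers form in about equal amounts and are carried on together.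

Step 8
Reactants: 9 (6E,10S)-3-bromo-2,6,10-trimethyl-10-[(triethylsilyl)oxy]dodeca-6,11-dien-2-ol
Product: 10 triethyl{[(3S,5R)-5-bromo-5-[(2S,5R)-5-bromo-2,6,6-trimethyloxan-2-yl]-3-methylpent-1-en-3-yl]oxy}silane
Conditions: TBCO (1.1 equiv), CH2Cl2, 0 °C → rt; chromatographic separation of the diastereomers
Reagents that add atoms: 2,4,4,6-tetrabromocyclohexa-2,5-dien-1-one, O=C1C(Br)=CC(Br)(Br)C=C1Br
Why: Bromoetherification, in which the tertiary C11–OH opens the 6,7-bromonium ion at the tertiary C7 in a 6-exo chair with the C10 bromide and the C6 branch equatorial and with anti addition across the (E)-alkene, converts the 10R bromohydrin into the 6R,7S,10R oxane 10, while the 10S bromohydrin gives the 6S,7R,10S diastereomer that is removed here.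

Step 9
Reactants: 10 triethyl{[(3S,5R)-5-bromo-5-[(2S,5R)-5-bromo-2,6,6-trimethyloxan-2-yl]-3-methylpent-1-en-3-yl]oxy}silane
Product: 11 (3S,5R)-5-bromo-5-[(2S,5R)-5-bromo-2,6,6-trimethyloxan-2-yl]-3-methylpent-1-en-3-ol
Conditions: HF·pyridine, THF/pyridine, 0 °C → rt
Reagents that add atoms: none
Why: Fluoride-driven Si–O cleavage (desilylation) under buffered, non-basic conditions frees the tertiary allylic alcohol without eliminating either secondary bromide or touching any stereocentre.

## Compound list

1 | (S)-(+)-linalool, (3S)-3,7-dimethylocta-1,6-dien-3-ol | C=C[C@@](C)(O)CCC=C(C)C | starting material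
2 | triethyl{[(3S)-3,7-dimethylocta-1,6-dien-3-yl]oxy}silane | C=C[C@@](C)(O[Si](CC)(CC)CC)CCC=C(C)C | intermediate
3 | (4S)-4-methyl-4-[(triethylsilyl)oxy]hex-5-enal | C=C[C@@](C)(O[Si](CC)(CC)CC)CCC=O | intermediate
4 | (3RS,6S)-2,6-dimethyl-6-[(triethylsilyl)oxy]octa-1,7-dien-3-ol | C=C[C@@](C)(O[Si](CC)(CC)CC)CCC(O)C(C)=C | intermediate
5 | (6S)-3-[(1-ethoxyethenyl)oxy]-2,6-dimethyl-6-[(triethylsilyl)oxy]octa-1,7-diene (mixed ketene acetal, both C3 epimers) | C=C[C@@](C)(O[Si](CC)(CC)CC)CCC(OC(=C)OCC)C(C)=C | intermediate (not isolated)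
6 | ethyl (4E,8S)-4,8-dimethyl-8-[(triethylsilyl)oxy]deca-4,9-dienoate | C=C[C@@](C)(O[Si](CC)(CC)CC)CC/C=C(\C)CCC(=O)OCC | intermediate
7 | (4E,8S)-4,8-dimethyl-8-[(triethylsilyl)oxy]deca-4,9-dienal | C=C[C@@](C)(O[Si](CC)(CC)CC)CC/C=C(\C)CCC=O | intermediate
8 | triethyl{[(3S,6E)-3,7,11-trimethyldodeca-1,6,10-trien-3-yl]oxy}silane | C=C[C@@](C)(O[Si](CC)(CC)CC)CC/C=C(\C)CCC=C(C)C | intermediate
9 | (6E,10S)-3-bromo-2,6,10-trimethyl-10-[(triethylsilyl)oxy]dodeca-6,11-dien-2-ol, 3R and 3S about 1:1 (3R leads to the target) | C=C[C@@](C)(O[Si](CC)(CC)CC)CC/C=C(\C)CCC(Br)C(C)(C)O | intermediate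
10 | triethyl{[(3S,5R)-5-bromo-5-[(2S,5R)-5-bromo-2,6,6-trimethyloxan-2-yl]-3-methylpent-1-en-3-yl]oxy}silane | C=C[C@@](C)(O[Si](CC)(CC)CC)CC[C@@H](Br)[C@]1(C)CC[C@@H](Br)C(C)(C)O1 | intermediate
11 | (3S,5R)-5-bromo-5-[(2S,5R)-5-bromo-2,6,6-trimethyloxan-2-yl]-3-methylpent-1-en-3-ol | C=C[C@@](C)(O)CC[C@@H](Br)[C@]1(C)CC[C@@H](Br)C(C)(C)O1 | target

## Step count and risks

Total step count: 9. Longest linear sequence: 9 steps (fully linear from 1).

The three steps most likely to fail:

Step 7. The internal 6,7-alkene can compete for NBS, and C10 is formed with no facial bias, so at most half of the material has the right configuration. Fallback: setting out from aldehyde 7, transfer an isopropylidene unit with Ph2S=CMe2 (from isopropyldiphenylsulfonium tetrafluoroborate and t-BuLi, THF, −78 °C) to give the terminal epoxide F2. Opening it at the secondary carbon with Li2NiBr4 (THF, 0 °C) bypasses 8 and returns to the route at bromohydrin 9. This removes the site-selectivity problem but still gives both C10 epimers.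

Step 8. TBCO cyclisations are often low-yielding; the silylated C3 oxygen may attack the bromonium ion, and the preference for the C6 branch equatorial may be modest. Fallback: setting out from 9, close the ring by oxymercuration (Hg(OCOCF3)2, MeNO2, 0 °C; then aq. KBr) to the alkylmercury bromide F3. Replacing mercury by bromine with retention (Br2, pyridine, −40 °C, dark) returns to the route at 10.

Step 2. Ozone may also attack the vinyl group or over-oxidise. Fallback: setting out from 2, epoxidise the trisubstituted alkene selectively (mCPBA, NaHCO3, CH2Cl2, 0 °C) to the 6,7-epoxide F1. Cleaving it with HIO4·2H2O (THF/Et2O, 0 °C) returns to the route at aldehyde 3.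

Further compounds
F1 | step 2 | triethyl{[(3S)-5-(3,3-dimethyloxiran-2-yl)-3-methylpent-1-en-3-yl]oxy}silane, both oxirane epimers | C=C[C@@](C)(O[Si](CC)(CC)CC)CCC1OC1(C)C
F2 | step 7 | triethyl{[(3S,6E)-9-(3,3-dimethyloxiran-2-yl)-3,7-dimethylnona-1,6-dien-3-yl]oxy}silane, both oxirane epimers | C=C[C@@](C)(O[Si](CC)(CC)CC)CC/C=C(\C)CCC1OC1(C)C
F3 | step 8 | bromo{(1R,3S)-1-[(2S,5R)-5-bromo-2,6,6-trimethyloxan-2-yl]-3-methyl-3-[(triethylsilyl)oxy]pent-4-en-1-yl}mercury | C=C[C@@](C)(O[Si](CC)(CC)CC)CC[C@@H]([Hg]Br)[C@]1(C)CC[C@@H](Br)C(C)(C)O1
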